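The route rests on cutting the C5–C6 bond of the cyclopentenone ring, between the spiro carbon C5 and the carbinol carbon C6. The chain that remains, C9(=O)–C8(OMe)=C7(OMe)–C6(=O)–CO2Me with Z geometry, is the oxidised form of a methyl 3,4-dimethoxyfuran-2-carboxylate. The precursor is therefore a flat 2-(2-furyl)furan-3(2H)-one that already holds the furanone and aryl rings. In one operation singlet oxygen dearomatises this furan, the enedione is released, and a chiral phosphoric acid steers the conrotatory closure of C5 onto C6. This gives the carbocycle, the tertiary alcohol, the spiro centre and both stereocentres. All six carbons involved come from one symmetrical furan diester.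

Key step: step 6

Numbering: target locants follow 1-oxaspiro[4.4]nonane. They are O1, C2 (aryl), C3 (=CH), C4 (furanone C=O), C5 (spiro), C6 (C(OH)CO2Me), C7 and C8 (C–OMe), and C9 (enone C=O). The same locants are used for the corresponding atoms of 10–12. The target is (5S,6R), with the C6 hydroxyl cis to O1.

The sense of induction of the phosphoric acid cannot be derived from a close precedent. Both antipodes of TRIP are commercial, and the one that leads to 13 is assigned by a first trial.

Step 1
Reactants: 1 dimethyl diglycolate (dimethyl 2,2'-oxydiacetate); 2 dimethyl oxalate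
Product: 3 dimethyl 3,4-dihydroxyfuran-2,5-dicarboxylate
Conditions: NaOMe (2.2 equiv), MeOH, reflux; then aq HCl
Reagents that add atoms: none
Why: Hinsberg-type double Claisen condensation of the two activated CH2 groups of 1 with both ester groups of 2, followed by enolisation to the aromatic dihydroxyfuran; no stereocentre is formed.

Step 2
Reactants: 3 dimethyl 3,4-dihydroxyfuran-2,5-dicarboxylate
Product: 4 dimethyl 3,4-dimethoxyfuran-2,5-dicarboxylate
Conditions: Me2SO4 (2.5 equiv), K2CO3, acetone, reflux
Reagents that add atoms: dimethyl sulfate, COS(=O)(=O)OC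
Why: Williamson-type O-methylation of the two acidic enolic hydroxyls, where the hard methylating agent should favour oxygen over carbon.

Step 3
Reactants: 4 dimethyl 3,4-dimethoxyfuran-2,5-dicarboxylate
Product: 5 methyl 5-(hydroxymethyl)-3,4-dimethoxyfuran-2-carboxylate
Conditions: LiBH4 (1.0 equiv), THF, 0 °C to rt; then H2O
Reagents that add atoms: none
Why: Borohydride reduction of one ester, where desymmetrisation rests on stoichiometry and on the first reduction removing the acceptor that activates the second ester through the ring.

Step 4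
Reactants: 6 1-(benzyloxy)-4-iodobenzene; 7 methyl propiolate
Product: 8 methyl 3-[4-(benzyloxy)phenyl]prop-2-ynoate
Conditions: PdCl2(PPh3)2 (2 mol%), CuI (4 mol%), K2CO3, THF, 65 °C
Reagents that add atoms: none
Why: Sonogashira coupling of an aryl iodide, run with an inorganic base so that no amine can add to the propiolate.

Step 5
Reactants: 5 methyl 5-(hydroxymethyl)-3,4-dimethoxyfuran-2-carboxylate; 8 methyl 3-[4-(benzyloxy)phenyl]prop-2-ynoate
Product: 10 methyl 5-{5-[4-(benzyloxy)phenyl]-3-oxo-2,3-dihydrofuran-2-yl}-3,4-dimethoxyfuran-2-carboxylate (racemic; C2 of the furanone is labile), via Z-enol ether 9 (not isolated)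
Conditions: KOt-Bu (0.1 equiv), THF, 0 °C; then KOt-Bu (1.5 equiv), −20 °C to rt, Ar; AcOH quench
Reagents that add atoms: none
Why: Anti oxa-Michael addition of the alkoxide puts oxygen and CO2Me cis, and a Dieckmann-type condensation of the furfurylic carbanion (acidified through the ring by its ester, as in Fiesselmann-type hydroxyheterole syntheses and in the closure of O-benzyl salicylates to 2-arylbenzofuran-3-ones) then closes the furanone, driven by the stable furanolate; the new centre is racemic and is erased in step 6.

Step 6
Reactants: 10 methyl 5-{5-[4-(benzyloxy)phenyl]-3-oxo-2,3-dihydrofuran-2-yl}-3,4-dimethoxyfuran-2-carboxylate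
Product: 13 methyl (5S,6R)-2-[4-(benzyloxy)phenyl]-6-hydroxy-7,8-dimethoxy-4,9-dioxo-1-oxaspiro[4.4]nona-2,7-diene-6-carboxylate, via furan endoperoxide 11 (not isolated), via Z-enedione keto ester 12 (not isolated)
Conditions: O2, hν (white LED), tetraphenylporphyrin (1 mol%), CH2Cl2, −78 °C; Me2S (1.2 equiv), −78 to −40 °C; ice-water wash, Na2SO4, solution used at once; TRIP [3,3'-bis(2,4,6-triisopropylphenyl)-1,1'-binaphthyl-2,2'-diyl hydrogen phosphate] (10 mol%) of the enantiomeric series that gives (5S,6R)-13, toluene/CH2Cl2, −40 °C
Reagents that add atoms: dioxygen, O=O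
Why: Proposed new method: singlet oxygen adds in a (4+2) mode across the two α-carbons of the dimethoxyfuran ring of 10 (future C6 and C9) to give the bicyclic endoperoxide 11, Me2S removes one peroxide oxygen, and the Z-enedione 12 settles as its hydrogen-bonded 2-acyl-3-hydroxyfuran enol, which is the ring-opened intermediate of a Piancatelli rearrangement reached from the oxidative side; protonation of the keto ester carbonyl by the phosphoric acid makes a 1,4-dihydroxypentadienyl cation that closes the C5–C6 bond by conrotatory 4π electrocyclisation (in aldol terms a 5-(enolexo)-exo-trig attack of the dearomatising furanol carbon on the ketone). The closest known reaction types are the one-pot photooxygenation, sulfide reduction and aldol closure of 2-alkylfurans to 4-hydroxycyclopent-2-enones and the chiral phosphoric acid catalysed aza-Piancatelli and Nazarov cyclisations, while the fully substituted termini, the spiro centre and the enantioselective oxygen variant are new. Relative configuration: the chelate between the C9 enol and the C4 carbonyl holds C4 in the outside position at C5, the acid-bound oxygen, a donor, takes the outside position at C6 with the ester inside, and conrotation places the two outside groups trans, so the C6 hydroxyl should come out cis to O1 as required. Absolute configuration: the chiral phosphate is hydrogen-bonded to both hydroxyl groups of the cation and should favour one sense of conrotation, which sets 5S and 6R in the same event. The step needs oxygenation of the dimethoxyfuran alone, secured by the keto tautomer of the furanone ring (an electron-poor vinylogous ester without a cisoid diene), and closure on the ketone instead of the ester carbonyl, secured by the five-membered transition state and the higher electrophilicity of the ketone. The acid is kept weak and the temperature low so that the lactol form of 12 does not ionise.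

Step 7
Reactants: 13 O-benzyl derivative of the target
Product: 14 methyl (5S,6R)-6-hydroxy-2-(4-hydroxyphenyl)-7,8-dimethoxy-4,9-dioxo-1-oxaspiro[4.4]nona-2,7-diene-6-carboxylate
Conditions: H2 (1 atm), 10% Pd/C, EtOAc, rt
Reagents that add atoms: none
Why: Hydrogenolysis of the aryl benzyl ether under neutral conditions, where the tetrasubstituted dimethoxyenone and the vinylogous-ester C2=C3 bond should be slow to hydrogenate and the absence of base excludes retro-aldol scrambling of C5 and C6.

Compound list
1 | dimethyl diglycolate | COC(=O)COCC(=O)OC | starting material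
2 | dimethyl oxalate | COC(=O)C(=O)OC | starting material
3 | dimethyl 3,4-dihydroxyfuran-2,5-dicarboxylate | COC(=O)c1oc(C(=O)OC)c(O)c1O | intermediate
4 | dimethyl 3,4-dimethoxyfuran-2,5-dicarboxylate | COC(=O)c1oc(C(=O)OC)c(OC)c1OC | intermediate
5 | methyl 5-(hydroxymethyl)-3,4-dimethoxyfuran-2-carboxylate | COC(=O)c1oc(CO)c(OC)c1OC | intermediate
6 | 1-(benzyloxy)-4-iodobenzene | Ic1ccc(OCc2ccccc2)cc1 | starting material
7 | methyl propiolate | C#CC(=O)OC | starting material
8 | methyl 3-[4-(benzyloxy)phenyl]prop-2-ynoate | COC(=O)C#Cc1ccc(OCc2ccccc2)cc1 | intermediate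
9 | methyl 5-({[(1Z)-1-[4-(benzyloxy)phenyl]-3-methoxy-3-oxoprop-1-en-1-yl]oxy}methyl)-3,4-dimethoxyfuran-2-carboxylate (not isolated) | COC(=O)/C=C(\OCc1oc(C(=O)OC)c(OC)c1OC)c1ccc(OCc2ccccc2)cc1 | intermediate
10 | methyl 5-{5-[4-(benzyloxy)phenyl]-3-oxo-2,3-dihydrofuran-2-yl}-3,4-dimethoxyfuran-2-carboxylate (racemic, labile centre) | COC(=O)c1oc(C2OC(c3ccc(OCc4ccccc4)cc3)=CC2=O)c(OC)c1OC | intermediate
11 | methyl 4-{5-[4-(benzyloxy)phenyl]-3-oxo-2,3-dihydrofuran-2-yl}-5,6-dimethoxy-2,3,7-trioxabicyclo[2.2.1]hept-5-ene-1-carboxylate (stereoisomer mixture, not isolated) | COC(=O)C12OOC(O1)(C1OC(c3ccc(OCc4ccccc4)cc3)=CC1=O)C(OC)=C2OC | intermediate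
12 | methyl (3Z)-5-{5-[4-(benzyloxy)phenyl]-3-hydroxyfuran-2-yl}-3,4-dimethoxy-2,5-dioxopent-3-enoate (not isolated) | COC(=O)C(=O)/C(OC)=C(OC)\C(=O)c1oc(cc1O)-c1ccc(OCc2ccccc2)cc1 | intermediate
13 | methyl (5S,6R)-2-[4-(benzyloxy)phenyl]-6-hydroxy-7,8-dimethoxy-4,9-dioxo-1-oxaspiro[4.4]nona-2,7-diene-6-carboxylate | COC(=O)[C@@]1(O)C(OC)=C(OC)C(=O)[C@]12OC(c1ccc(OCc3ccccc3)cc1)=CC2=O | intermediate
14 | methyl (5S,6R)-6-hydroxy-2-(4-hydroxyphenyl)-7,8-dimethoxy-4,9-dioxo-1-oxaspiro[4.4]nona-2,7-diene-6-carboxylate | COC(=O)[C@@]1(O)C(OC)=C(OC)C(=O)[C@]12OC(c1ccc(O)cc1)=CC2=O | target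

Total step count: 7. Longest linear sequence: 6 (steps 1, 2, 3, 5, 6, 7).

Steps most likely to fail

Step 6. Four things may go wrong.
- Oxygenation may occur at C5 through the enol tautomer of the furanone.
- Uncatalysed closure may proceed before the acid takes control.
- The torquoselectivity may be low, or the relative sense of closure may be wrong.
- The lactol form may ionise under acid, with loss of a methyl group.

The fallback uses known chemistry and sets out from 10. The same photooxygenation and Me2S reduction are run without the acid. The enedione is closed with catalytic Et3N, which is the established one-pot furan to 4-hydroxycyclopentenone protocol. This should give 13 as a racemate with its mirror image, methyl (5R,6S)-2-[4-(benzyloxy)phenyl]-6-hydroxy-7,8-dimethoxy-4,9-dioxo-1-oxaspiro[4.4]nona-2,7-diene-6-carboxylate F1. The two are separated by preparative chromatography on a chiral stationary phase. F1 is returned to achiral 12 by base-induced retro-aldol opening and closed again. The route is rejoined at 13.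

Step 5. Four things may go wrong.
- The alkoxide may transesterify the alkynoate.
- The enol ether geometry may drift.
- The furfurylic CH2 may not be acidic enough.
- The furanolate may autoxidise.

The fallback sets out from 5 and builds the furanone by the classical γ-hydroxy ynone route.
- MnO2 oxidation gives methyl 5-formyl-3,4-dimethoxyfuran-2-carboxylate F2.
- HC≡CMgBr at −78 °C adds to the aldehyde to give racemic methyl 5-(1-hydroxyprop-2-yn-1-yl)-3,4-dimethoxyfuran-2-carboxylate F3.
- Acyl Sonogashira coupling with 4-(benzyloxy)benzoyl chloride (PdCl2(PPh3)2, CuI, Et3N) gives methyl 5-{4-[4-(benzyloxy)phenyl]-1-hydroxy-4-oxobut-2-yn-1-yl}-3,4-dimethoxyfuran-2-carboxylate F4.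
- Et2NH adds to the ynone to give methyl 5-{(2E)-4-[4-(benzyloxy)phenyl]-2-(diethylamino)-1-hydroxy-4-oxobut-2-en-1-yl}-3,4-dimethoxyfuran-2-carboxylate F5.
- Dilute aqueous acid hydrolyses this to methyl 5-{4-[4-(benzyloxy)phenyl]-1-hydroxy-2,4-dioxobutyl}-3,4-dimethoxyfuran-2-carboxylate F6.
- F6 cyclodehydrates in the same medium, and the route is rejoined at 10.

Step 3. Over-reduction of both esters or a statistical mixture may result. The fallback sets out from 4. Saponification with one equivalent of KOH in MeOH, where the mono-potassium salt should precipitate, gives 5-(methoxycarbonyl)-3,4-dimethoxyfuran-2-carboxylic acid F7. BH3·SMe2 in THF then reduces the acid in preference to the ester. The route is rejoined at 5.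

Further compounds
F1 | step 6 | methyl (5R,6S)-2-[4-(benzyloxy)phenyl]-6-hydroxy-7,8-dimethoxy-4,9-dioxo-1-oxaspiro[4.4]nona-2,7-diene-6-carboxylate | COC(=O)[C@]1(O)C(OC)=C(OC)C(=O)[C@@]12OC(c1ccc(OCc3ccccc3)cc1)=CC2=O
F2 | step 5 | methyl 5-formyl-3,4-dimethoxyfuran-2-carboxylate | COC(=O)c1oc(C=O)c(OC)c1OC
F3 | step 5 | methyl 5-(1-hydroxyprop-2-yn-1-yl)-3,4-dimethoxyfuran-2-carboxylate (racemic) | COC(=O)c1oc(C(O)C#C)c(OC)c1OC
F4 | step 5 | methyl 5-{4-[4-(benzyloxy)phenyl]-1-hydroxy-4-oxobut-2-yn-1-yl}-3,4-dimethoxyfuran-2-carboxylate (racemic) | COC(=O)c1oc(C(O)C#CC(=O)c2ccc(OCc3ccccc3)cc2)c(OC)c1OC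
F5 | step 5 | methyl 5-{(2E)-4-[4-(benzyloxy)phenyl]-2-(diethylamino)-1-hydroxy-4-oxobut-2-en-1-yl}-3,4-dimethoxyfuran-2-carboxylate (racemic) | COC(=O)c1oc(C(O)/C(=C\C(=O)c2ccc(OCc3ccccc3)cc2)N(CC)CC)c(OC)c1OC
F6 | step 5 | methyl 5-{4-[4-(benzyloxy)phenyl]-1-hydroxy-2,4-dioxobutyl}-3,4-dimethoxyfuran-2-carboxylate (racemic) | COC(=O)c1oc(C(O)C(=O)CC(=O)c2ccc(OCc3ccccc3)cc2)c(OC)c1OC
F7 | step 3 | 5-(methoxycarbonyl)-3,4-dimethoxyfuran-2-carboxylic acid | COC(=O)c1oc(C(=O)O)c(OC)c1OC
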